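Ring B of the decalin is opened at C5–C6 and C7–C8 (labdane numbering), which makes C6–C7 a traceless two-carbon unit between the ring-fusion carbon C5 and the methyl-bearing alkene carbon C8. In the key step the C8 enolate of a monocyclic 1,3-diketone (ring A with the C10 quaternary centre, C5 and C9 as ketones) adds to vinyltriphenylphosphonium bromide, and the ylide so formed olefinates the non-enolisable C5 ketone: ring B closes in one operation. C10 comes from an asymmetric decarboxylative allylation; hydrogen atom transfer then sets the trans ring fusion, and the C9 ketone is turned into the C8=C9 alkene carrying a separately made butenolide side chain.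

Key step: step 7

Remarks: The decalin atoms carry labdane numbering (C1–C4 in ring A, C5 and C10 at the ring fusion, C6 and C7 the ring B methylenes, C8=C9 the alkene, C11–C16 the chain). It is assumed that the (R)-configured PHOX ligand and the (R)-configured phosphoric acid give the (R)-configured products shown, by analogy with their reaction classes; if the sense were opposite, the antipodal catalyst would be used. The side-chain diol is carried without protecting groups.

**Decalin fragment**

Step 1
Reactants: 1 2,2,6-trimethylcyclohexan-1-one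
Product: 2 allyl 2,6,6-trimethylcyclohex-1-en-1-yl carbonate
Conditions: LiN(SiMe3)2, THF, 0 °C; allyl chloroformate, −78 °C to rt
Reagents that add atoms: allyl chloroformate, C=CCOC(Cl)=O
Why: The ketone has a single enolisable position (C10), and the hindered tetrasubstituted lithium enolate should be acylated at oxygen (enol carbonate formation).

Step 2
Reactants: 2 allyl 2,6,6-trimethylcyclohex-1-en-1-yl carbonate
Product: 3 (2R)-2-allyl-2,6,6-trimethylcyclohexan-1-one
Conditions: Pd2(dba)3 (2.5 mol%), (R)-t-BuPHOX (6 mol%), THF, 25 °C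
Reagents that add atoms: none
Why: Decarboxylative asymmetric allylic alkylation (Tsuji allylation): ionisation and loss of CO2 give an allylpalladium enolate, and the PHOX ligand selects the enolate face in the C–C bond-forming step, which sets the quaternary C10.

Step 3
Reactants: 3 (2R)-2-allyl-2,6,6-trimethylcyclohexan-1-one
Product: 4 (6R)-2,2,6-trimethyl-6-[(1E)-prop-1-en-1-yl]cyclohexan-1-one
Conditions: RuHCl(CO)(PPh3)3 (5 mol%), toluene, 80 °C
Reagents that add atoms: none
Why: Ruthenium hydride-catalysed alkene isomerisation (hydrometalation/β-hydride elimination) should move the terminal double bond one position to the internal E-alkene and stop there because C10 is quaternary; the stereocentre is not touched.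

Step 4
Reactants: 4 (6R)-2,2,6-trimethyl-6-[(1E)-prop-1-en-1-yl]cyclohexan-1-one
Product: 5 (1R)-1,3,3-trimethyl-2-oxocyclohexane-1-carbaldehyde
Conditions: O3, CH2Cl2, −78 °C; Me2S, −78 °C to rt
Reagents that add atoms: ozone, [O-][O+]=O
Why: Ozonolysis with reductive work-up cleaves the propenyl group to the neopentylic aldehyde (C9); C10 carries no hydrogen and cannot epimerise.

Step 5
Reactants: 5 (1R)-1,3,3-trimethyl-2-oxocyclohexane-1-carbaldehyde
Product: 6 (2R)-2-(1-hydroxypropyl)-2,6,6-trimethylcyclohexan-1-one (carbinol epimers)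
Conditions: EtMgBr, THF, −78 °C; sat. aq NH4Cl, −78 °C
Reagents that add atoms: ethylmagnesium bromide, CC[Mg]Br
Why: Grignard addition is chemoselective for the aldehyde because the ring ketone sits between two quaternary carbons; the new carbinol centre is not controlled (it is oxidised in step 6), and the cold quench should prevent retro-aldol cleavage of the magnesium aldolate.

Step 6
Reactants: 6 (2R)-2-(1-hydroxypropyl)-2,6,6-trimethylcyclohexan-1-one
Product: 7 (6R)-2,2,6-trimethyl-6-propanoylcyclohexan-1-one
Conditions: Dess–Martin periodinane, CH2Cl2, rt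
Reagents that add atoms: none
Why: Dess–Martin oxidation of the secondary alcohol under non-basic conditions should give the 1,3-diketone without retro-Claisen cleavage at the quaternary C10.

Step 7
Reactants: 7 (6R)-2,2,6-trimethyl-6-propanoylcyclohexan-1-one
Product: 10 (8aS)-2,5,5,8a-tetramethyl-3,5,6,7,8,8a-hexahydronaphthalen-1(2H)-one (C2 epimers), via potassium enolate 8 (not isolated), via phosphonium ylide 9 (not isolated)
Conditions: KN(SiMe3)2 (1.05 equiv), THF, −78 °C; vinyltriphenylphosphonium bromide, −78 °C to rt; then toluene, 110 °C, high dilution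
Reagents that add atoms: vinyltriphenylphosphonium bromide, C=C[P+](c1ccccc1)(c1ccccc1)c1ccccc1.[Br-]
Why: The base removes the only acidic proton of 7 (on C8; the C5 ketone has no α-hydrogen), and enolate 8 adds through carbon to the cationic Michael acceptor, which forms C7–C8 and places a non-stabilised ylide (9) on C6. The ylide carbon then attacks the C5 carbonyl and the oxaphosphetane collapses to Ph3PO and the C5=C6 double bond, so the second bond of ring B is made in the same flask. The closest known reaction type is the Michael-initiated intramolecular Wittig annulation of carbanions with vinylphosphonium salts (Schweizer reaction). Ring B closes by 6-exo-trig addition of the ylide carbon to the C5 carbonyl; attack on the C9 carbonyl would give a cyclobutene and is not expected. The only new stereocentre is C8, which is left uncontrolled because it becomes sp2 in step 9; C10 is quaternary and cannot epimerise, and C5 is set in step 8. The step needs C- rather than O-alkylation of the enolate and olefination of a carbonyl flanked by two quaternary carbons; the soft cationic acceptor, the fact that the ylide is the most stable carbanion available in 9, the six-membered intramolecular geometry and heating are what should secure this.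

Step 8
Reactants: 10 (8aS)-2,5,5,8a-tetramethyl-3,5,6,7,8,8a-hexahydronaphthalen-1(2H)-one
Product: 11 (4aS,8aS)-2,5,5,8a-tetramethyloctahydronaphthalen-1(2H)-one (C2 epimers)
Conditions: Mn(dpm)3 (10 mol%), PhSiH3, t-BuOOH, i-PrOH, 22 °C
Reagents that add atoms: none
Why: Mukaiyama-type hydrogen atom transfer hydrogenation: a hydrogen atom adds to C6 to give the tertiary C5 radical, which should take up the second hydrogen axially from the α face, opposite the axial methyl groups on C10 and C4, and so give the trans ring fusion (5S).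

Step 9
Reactants: 11 (4aS,8aS)-2,5,5,8a-tetramethyloctahydronaphthalen-1(2H)-one
Product: 12 (4aS,8aS)-2,5,5,8a-tetramethyl-3,4,4a,5,6,7,8,8a-octahydronaphthalen-1-yl trifluoromethanesulfonate
Conditions: KN(SiMe3)2, THF, −78 to 0 °C; PhNTf2, 0 °C to rt; sat. aq NH4Cl
Reagents that add atoms: N-phenylbis(trifluoromethanesulfonimide), FC(F)(F)S(=O)(=O)N(c1ccccc1)S(=O)(=O)C(F)(F)F
Why: Deprotonation can occur only at C8 (C10 is quaternary), so O-triflation of the enolate gives the tetrasubstituted enol triflate regiospecifically and places the C8=C9 double bond of the target (enol triflate formation); both C8 epimers converge.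

Step 10
Reactants: 12 (4aS,8aS)-2,5,5,8a-tetramethyl-3,4,4a,5,6,7,8,8a-octahydronaphthalen-1-yl trifluoromethanesulfonate
Product: 13 (4aS,8aS)-5-ethenyl-1,1,4a,6-tetramethyl-1,2,3,4,4a,7,8,8a-octahydronaphthalene
Conditions: tributyl(vinyl)stannane, Pd(PPh3)4 (5 mol%), LiCl, THF, 66 °C
Reagents that add atoms: tributyl(vinyl)stannane, C=C[Sn](CCCC)(CCCC)CCCC
Why: Stille coupling of the enol triflate (chloride-promoted) should install C11–C12 as a vinyl group on C9 without moving the ring alkene.

**Side-chain fragment**

Step 11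
Reactants: 14 furan-3-carbaldehyde
Product: 15 (1R)-1-(furan-3-yl)but-3-yn-1-ol
Conditions: allenylboronic acid pinacol ester, (R)-TRIP phosphoric acid (5 mol%), 4 Å molecular sieves, toluene, 0 °C
Reagents that add atoms: allenylboronic acid pinacol ester, C=C=CB1OC(C)(C)C(C)(C)O1
Why: Chiral phosphoric acid-catalysed propargylation of the aldehyde with the allenylboronate proceeds through a closed six-membered transition state (SE2′ attack) in which the catalyst selects the aldehyde face and sets the C16 carbinol as R.

Step 12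
Reactants: 15 (1R)-1-(furan-3-yl)but-3-yn-1-ol
Product: 16 (5R)-5-(furan-3-yl)pent-2-yne-1,5-diol
Conditions: n-BuLi (2.2 equiv), THF, −78 °C; paraformaldehyde, −78 °C to rt; sat. aq NH4Cl
Reagents that add atoms: paraformaldehyde (formaldehyde equivalent), C=O
Why: Double deprotonation (alkoxide and acetylide) followed by addition of the lithium acetylide to formaldehyde should give the propargylic alcohol that becomes the hydroxymethyl group on C13 (acetylide hydroxymethylation).

Step 13
Reactants: 16 (5R)-5-(furan-3-yl)pent-2-yne-1,5-diol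
Product: 17 4-[(1R)-1,5-dihydroxypent-3-yn-1-yl]-5-hydroxyfuran-2(5H)-one (hemiacetal epimers)
Conditions: O2, visible light, Rose Bengal (cat.), i-Pr2NEt, CH2Cl2, −78 °C
Reagents that add atoms: dioxygen, O=O
Why: Singlet oxygen [4+2] cycloaddition to the furan gives an endoperoxide, and the hindered amine removes the proton at the ring carbon remote from the substituent, so the 4-substituted 5-hydroxybutenolide should form regioselectively; the alkyne is inert to singlet oxygen.

Step 14
Reactants: 17 4-[(1R)-1,5-dihydroxypent-3-yn-1-yl]-5-hydroxyfuran-2(5H)-one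
Product: 18 4-[(1R)-1,5-dihydroxypent-3-yn-1-yl]furan-2(5H)-one
Conditions: NaBH4, EtOH, 0 °C; then 1 M HCl
Reagents that add atoms: none
Why: NaBH4 reduces the ring-opened aldehyde form of the hydroxybutenolide, and acidification closes the lactone on the new primary alcohol; the C16 hydroxyl is trans to the carboxyl group across the ring alkene and cannot lactonise.

Step 15
Reactants: 18 4-[(1R)-1,5-dihydroxypent-3-yn-1-yl]furan-2(5H)-one
Product: 19 4-[(1R,3E)-1,5-dihydroxy-4-(tributylstannyl)pent-3-en-1-yl]furan-2(5H)-one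
Conditions: Bu3SnH, Pd(PPh3)2Cl2 (2 mol%), THF, 0 °C
Reagents that add atoms: tributyltin hydride, CCCC[SnH](CCCC)CCCC
Why: Palladium-catalysed syn-hydrostannation of the alkyne, with tin delivered to the carbon next to the propargylic hydroxymethyl group, should give the E-vinylstannane in which hydrogen and tin are cis.

Step 16
Reactants: 19 4-[(1R,3E)-1,5-dihydroxy-4-(tributylstannyl)pent-3-en-1-yl]furan-2(5H)-one
Product: 20 4-[(1R,3E)-1,5-dihydroxy-4-iodopent-3-en-1-yl]furan-2(5H)-one
Conditions: I2, CH2Cl2, 0 °C
Reagents that add atoms: iodine, II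
Why: Iododestannylation is an electrophilic ipso substitution that proceeds with retention of alkene geometry and should give the E-vinyl iodide.

**Union**

Step 17
Reactants: 13 (4aS,8aS)-5-ethenyl-1,1,4a,6-tetramethyl-1,2,3,4,4a,7,8,8a-octahydronaphthalene; 20 4-[(1R,3E)-1,5-dihydroxy-4-iodopent-3-en-1-yl]furan-2(5H)-one
Product: 22 4-[(1R,3Z)-1-hydroxy-4-(hydroxymethyl)-6-[(4aS,8aS)-2,5,5,8a-tetramethyl-3,4,4a,5,6,7,8,8a-octahydronaphthalen-1-yl]hex-3-en-1-yl]furan-2(5H)-one (target), via alkylborane 21 (not isolated)
Conditions: 9-BBN, THF, 0 °C to rt; then 3 M aq K3PO4, 20, Pd(dppf)Cl2 (5 mol%), AsPh3 (10 mol%), DMF, rt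
Reagents that add atoms: none
Why: Hydroboration of 13 with 9-BBN is selective for the terminal carbon of the vinyl group over the tetrasubstituted ring alkene, and the B-alkyl Suzuki–Miyaura coupling of 21 with 20 forms C12–C13 with retention of the vinyl iodide geometry, which gives the Z-alkene with the hydroxymethyl group cis to C15; no stereocentre is formed or touched.

**Compound list**

1 | 2,2,6-trimethylcyclohexan-1-one | CC1CCCC(C)(C)C1=O | starting material
2 | allyl 2,6,6-trimethylcyclohex-1-en-1-yl carbonate | C=CCOC(=O)OC1=C(C)CCCC1(C)C | intermediate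
3 | (2R)-2-allyl-2,6,6-trimethylcyclohexan-1-one | C=CC[C@@]1(C)CCCC(C)(C)C1=O | intermediate
4 | (6R)-2,2,6-trimethyl-6-[(1E)-prop-1-en-1-yl]cyclohexan-1-one | C/C=C/[C@@]1(C)CCCC(C)(C)C1=O | intermediate
5 | (1R)-1,3,3-trimethyl-2-oxocyclohexane-1-carbaldehyde | O=C[C@@]1(C)CCCC(C)(C)C1=O | intermediate
6 | (2R)-2-(1-hydroxypropyl)-2,6,6-trimethylcyclohexan-1-one (carbinol epimers) | CCC(O)[C@@]1(C)CCCC(C)(C)C1=O | intermediate
7 | (6R)-2,2,6-trimethyl-6-propanoylcyclohexan-1-one | CCC(=O)[C@@]1(C)CCCC(C)(C)C1=O | intermediate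
8 | potassium 1-[(1R)-1,3,3-trimethyl-2-oxocyclohexyl]prop-1-en-1-olate (potassium enolate of 7) | CC=C([O-])[C@@]1(C)CCCC(C)(C)C1=O.[K+] | intermediate
9 | (6R)-2,2,6-trimethyl-6-[2-methyl-4-(triphenylphosphoranylidene)butanoyl]cyclohexan-1-one (phosphonium ylide) | CC(CC=P(c1ccccc1)(c1ccccc1)c1ccccc1)C(=O)[C@@]1(C)CCCC(C)(C)C1=O | intermediate
10 | (8aS)-2,5,5,8a-tetramethyl-3,5,6,7,8,8a-hexahydronaphthalen-1(2H)-one (C2 epimers) | CC1CC=C2C(C)(C)CCC[C@]2(C)C1=O | intermediate
11 | (4aS,8aS)-2,5,5,8a-tetramethyloctahydronaphthalen-1(2H)-one (C2 epimers) | CC1CC[C@H]2C(C)(C)CCC[C@]2(C)C1=O | intermediate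
12 | (4aS,8aS)-2,5,5,8a-tetramethyl-3,4,4a,5,6,7,8,8a-octahydronaphthalen-1-yl trifluoromethanesulfonate | CC1=C(OS(=O)(=O)C(F)(F)F)[C@@]2(C)CCCC(C)(C)[C@@H]2CC1 | intermediate
13 | (4aS,8aS)-5-ethenyl-1,1,4a,6-tetramethyl-1,2,3,4,4a,7,8,8a-octahydronaphthalene | CC1=C(C=C)[C@@]2(C)CCCC(C)(C)[C@@H]2CC1 | intermediate
14 | furan-3-carbaldehyde | O=Cc1ccoc1 | starting material
15 | (1R)-1-(furan-3-yl)but-3-yn-1-ol | C#CC[C@@H](O)c1ccoc1 | intermediate
16 | (5R)-5-(furan-3-yl)pent-2-yne-1,5-diol | OCC#CC[C@@H](O)c1ccoc1 | intermediate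
17 | 4-[(1R)-1,5-dihydroxypent-3-yn-1-yl]-5-hydroxyfuran-2(5H)-one (hemiacetal epimers) | OCC#CC[C@@H](O)C1=CC(=O)OC1O | intermediate
18 | 4-[(1R)-1,5-dihydroxypent-3-yn-1-yl]furan-2(5H)-one | OCC#CC[C@@H](O)C1=CC(=O)OC1 | intermediate
19 | 4-[(1R,3E)-1,5-dihydroxy-4-(tributylstannyl)pent-3-en-1-yl]furan-2(5H)-one | CCCC[Sn](CCCC)(CCCC)/C(=C/C[C@@H](O)C1=CC(=O)OC1)CO | intermediate
20 | 4-[(1R,3E)-1,5-dihydroxy-4-iodopent-3-en-1-yl]furan-2(5H)-one | I/C(=C/C[C@@H](O)C1=CC(=O)OC1)CO | intermediate
21 | 9-{2-[(4aS,8aS)-2,5,5,8a-tetramethyl-3,4,4a,5,6,7,8,8a-octahydronaphthalen-1-yl]ethyl}-9-borabicyclo[3.3.1]nonane | CC1=C(CCB2C3CCCC2CCC3)[C@@]2(C)CCCC(C)(C)[C@@H]2CC1 | intermediate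
22 | 4-[(1R,3Z)-1-hydroxy-4-(hydroxymethyl)-6-[(4aS,8aS)-2,5,5,8a-tetramethyl-3,4,4a,5,6,7,8,8a-octahydronaphthalen-1-yl]hex-3-en-1-yl]furan-2(5H)-one | CC1=C(CC/C(=C/C[C@@H](O)C2=CC(=O)OC2)CO)[C@@]2(C)CCCC(C)(C)[C@@H]2CC1 | target

**Totals and risks**

Total step count: 17. Longest linear sequence: 11 steps (steps 1–10 and 17).

Steps most likely to fail:

1. Step 7. The ylide may fail to add to the C5 carbonyl, which is shielded by the two neighbouring quaternary carbons, so that proton transfer or decomposition of the ylide takes over. The fallback sets out from 7 and comes back at 10. The enolate of 7 (LiN(i-Pr)2, THF, −78 °C) is alkylated at C8 with allyl bromide to give (6R)-2,2,6-trimethyl-6-(2-methylpent-4-enoyl)cyclohexan-1-one F1. Ozonolysis (O3, CH2Cl2, −78 °C; Me2S) gives 3-methyl-4-oxo-4-[(1R)-1,3,3-trimethyl-2-oxocyclohexyl]butanal F2. An intramolecular McMurry coupling (TiCl3(DME)1.5, Zn–Cu couple, DME, reflux, slow addition) then joins the aldehyde carbon to C5 and should give 10. Reductive carbonyl coupling on low-valent titanium is much less sensitive to steric shielding than polar addition, and the neopentylic C9 ketone is expected to react more slowly than the aldehyde-initiated six-ring closure.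

2. Step 8. The tertiary C5 radical sits β to the C9 carbonyl and may undergo a 1,2-acyl shift (Dowd–Beckwith rearrangement) before it is reduced, or the second hydrogen transfer may lack facial selectivity. The fallback sets out from 10 and comes back at 11. The C9 ketone is reduced (NaBH4, CeCl3, MeOH, 0 °C) to (8aS)-2,5,5,8a-tetramethyl-1,2,3,5,6,7,8,8a-octahydronaphthalen-1-ol F3. Hydrogen atom transfer hydrogenation (Mn(dpm)3, PhSiH3, t-BuOOH, i-PrOH) is run on this alcohol, whose C5 radical has no acyl neighbour to migrate, and should give (4aS,8aS)-2,5,5,8a-tetramethyldecahydronaphthalen-1-ol F4. Dess–Martin oxidation returns the ketone 11.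

3. Step 17. The aqueous base needed for transmetalation may degrade the butenolide (ring opening or γ-deprotonation) while the hindered alkylborane transmetalates slowly. The fallback sets out from 13 and comes back at 22 under base-free conditions. Hydroboration with 9-BBN followed by iodinolysis (I2, NaOMe, MeOH) gives (4aS,8aS)-5-(2-iodoethyl)-1,1,4a,6-tetramethyl-1,2,3,4,4a,7,8,8a-octahydronaphthalene F5. Zinc insertion (Zn dust, LiCl, THF) gives {2-[(4aS,8aS)-2,5,5,8a-tetramethyl-3,4,4a,5,6,7,8,8a-octahydronaphthalen-1-yl]ethyl}zinc iodide F6. This is added slowly to 20 in a Negishi coupling (Pd(OAc)2, SPhos, THF, rt), where slow addition lets the coupling outrun protonation by the free hydroxyl groups, and should give 22.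

**Further compounds**

F1 | step 7 | (6R)-2,2,6-trimethyl-6-(2-methylpent-4-enoyl)cyclohexan-1-one | C=CCC(C)C(=O)[C@@]1(C)CCCC(C)(C)C1=O
F2 | step 7 | 3-methyl-4-oxo-4-[(1R)-1,3,3-trimethyl-2-oxocyclohexyl]butanal | O=CCC(C)C(=O)[C@@]1(C)CCCC(C)(C)C1=O
F3 | step 8 | (8aS)-2,5,5,8a-tetramethyl-1,2,3,5,6,7,8,8a-octahydronaphthalen-1-ol | CC1CC=C2C(C)(C)CCC[C@]2(C)C1O
F4 | step 8 | (4aS,8aS)-2,5,5,8a-tetramethyldecahydronaphthalen-1-ol | CC1CC[C@H]2C(C)(C)CCC[C@]2(C)C1O
F5 | step 17 | (4aS,8aS)-5-(2-iodoethyl)-1,1,4a,6-tetramethyl-1,2,3,4,4a,7,8,8a-octahydronaphthalene | CC1=C(CCI)[C@@]2(C)CCCC(C)(C)[C@@H]2CC1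
F6 | step 17 | {2-[(4aS,8aS)-2,5,5,8a-tetramethyl-3,4,4a,5,6,7,8,8a-octahydronaphthalen-1-yl]ethyl}zinc iodide | CC1=C(CC[Zn]I)[C@@]2(C)CCCC(C)(C)[C@@H]2CC1
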